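**Retrosynthetic overview**

1. The target comes from its methyl ester bis(aryl silyl ether) by one hydroxide deprotection at the end.
2. The oxepine is the only ring made (the arene is bought); it is closed late by ring-closing metathesis at C5=C6 from an acyclic tertiary ether carrying a but-3-enyl group and a 2-substituted allyl ether.
3. The (E)-allylic alcohol comes from SeO2 oxidation of a prenyl terminus before ring closure; the tertiary ether C–O bond comes from a tertiary alcohol and the primary allylic triflate of a C9 dienol (methallyl alcohol dianion plus prenyl bromide).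
4. The quaternary stereocentre comes from a squaramide-catalysed enantioselective decarboxylative aldol addition of an aroylacetic acid to methyl 2-oxohex-5-enoate (the new step).
5. Building blocks: 2′,5′-dihydroxyacetophenone, but-3-enylmagnesium bromide, dimethyl oxalate, methallyl alcohol, prenyl bromide.

Assumption: the squaramide in step 4 is defined as the pseudo-enantiomer that gives (S)-10, and the configuration of 10 is checked (X-ray or CD) before going on.
Convention: a salt of a product that is only protonated on work-up is not numbered separately.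

**Route**

Step 1
Reactants: 1 but-3-en-1-ylmagnesium bromide; 2 dimethyl oxalate
Product: 4 methyl 2-oxohex-5-enoate, via magnesium hemiketal alkoxide 3 (not isolated)
Conditions: 2 (2 equiv), THF, −78 °C, slow addition of 1; then 1 M HCl, −78 to 0 °C
Reagents that add atoms: none
Why: Grignard acylation of an oxalate diester stops at the tetrahedral magnesium hemiketal 3 at −78 °C, which releases the α-keto ester only on acidic work-up, so over-addition is avoided.

Step 2
Reactants: 5 1-(2,5-dihydroxyphenyl)ethan-1-one
Product: 6 1-[2,5-bis(tert-butyldimethylsilyloxy)phenyl]ethan-1-one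
Conditions: TBSCl (2.5 equiv), imidazole (5 equiv), DMF, rt to 40 °C
Reagents that add atoms: tert-butyldimethylsilyl chloride, CC(C)(C)[Si](C)(C)Cl
Why: Standard silyl ether protection of both phenols masks the hydroquinone against oxidation and O-alkylation, and aryl silyl ethers fall off with hydroxide in the last step.

Step 3
Reactants: 6 1-[2,5-bis(tert-butyldimethylsilyloxy)phenyl]ethan-1-one
Product: 8 3-[2,5-bis(tert-butyldimethylsilyloxy)phenyl]-3-oxopropanoic acid, via lithium enolate 7 (not isolated)
Conditions: LiN(iPr)2 (1.15 equiv), THF, −78 °C, 30 min; CO2 (g), −78 °C; cold 1 M HCl to pH 2–3, extract at 0 °C, use at once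
Reagents that add atoms: carbon dioxide, O=C=O
Why: Enolate carboxylation of the kinetic lithium enolate with CO2 gives the aroylacetic acid, which is kept cold to prevent decarboxylation and silyl migration.

Step 4
Reactants: 8 3-[2,5-bis(tert-butyldimethylsilyloxy)phenyl]-3-oxopropanoic acid; 4 methyl 2-oxohex-5-enoate
Product: 10 methyl (2S)-2-{2-[2,5-bis(tert-butyldimethylsilyloxy)phenyl]-2-oxoethyl}-2-hydroxyhex-5-enoate, via carboxylated aldol adduct 9 (not isolated)
Conditions: 4 (1.5 equiv), 3,5-bis(trifluoromethyl)phenyl squaramide of 9-amino-9-deoxy-epi-quinidine or 9-amino-9-deoxy-epi-quinine (10 mol%, the one found to give the (2S) product in a two-run screen), MTBE, −10 to 0 °C, 48–72 h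
Reagents that add atoms: none
Why: Proposed new method: an enantioselective decarboxylative aldol addition of an aroylacetic acid to an enolisable alkyl α-keto ester, an acceptor class not shown for this reaction to my knowledge. The quinuclidine of the catalyst is protonated by 8 and holds its β-keto carboxylate as an ion pair, while the two squaramide N–H bonds bind the s-trans 1,2-dicarbonyl of 4; only the ester side offers a second hydrogen-bond acceptor, so ester and but-3-enyl are told apart and the enol carbon of 8 is delivered to one ketone face, setting the (S) quaternary centre in 9, which then loses CO2 to give 10. Because the amine is tied up as an ammonium carboxylate, little free base is left to enolise 4, which should suppress its self-aldol reaction. The closest known reactions are cinchona squaramide- or thiourea-catalysed decarboxylative aldol additions of β-keto acids to isatins and aryl trifluoromethyl ketones, and cinchona-catalysed nitroaldol additions to alkyl α-keto esters.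

Step 5
Reactants: 11 2-methylprop-2-en-1-ol; 12 1-bromo-3-methylbut-2-ene
Product: 14 6-methyl-2-methylidenehept-5-en-1-ol, via dilithio dianion of methallyl alcohol 13 (not isolated)
Conditions: n-BuLi (2.2 equiv), TMEDA (2.2 equiv), Et2O, 0 °C to rt, 20 h; then 12 (0.9 equiv), −78 °C to rt; H2O
Reagents that add atoms: none
Why: Dianion alkylation: the carbon terminus of the methallyl alcohol dianion displaces the primary allylic bromide by SN2, and since both carbon termini of the 2-substituted allyl anion are equivalent only one constitution can form.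

Step 6
Reactants: 14 6-methyl-2-methylidenehept-5-en-1-ol; 10 methyl (2S)-2-{2-[2,5-bis(tert-butyldimethylsilyloxy)phenyl]-2-oxoethyl}-2-hydroxyhex-5-enoate
Product: 16 methyl (2S)-2-{2-[2,5-bis(tert-butyldimethylsilyloxy)phenyl]-2-oxoethyl}-2-[(6-methyl-2-methylidenehept-5-en-1-yl)oxy]hex-5-enoate, via allylic triflate 15 (not isolated)
Conditions: 14 (1.5 equiv), Tf2O (1.4 equiv), 2,6-di-tert-butyl-4-methylpyridine (3 equiv), CH2Cl2, −78 °C, 20 min; then 10 (1.0 equiv), −78 to −10 °C
Reagents that add atoms: none
Why: O-alkylation of the hindered tertiary alcohol by a primary allylic triflate with a non-nucleophilic pyridine as acid scavenger forms no alkoxide, so retro-aldol cleavage cannot occur and the stereocentre is untouched.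

Step 7
Reactants: 16 methyl (2S)-2-{2-[2,5-bis(tert-butyldimethylsilyloxy)phenyl]-2-oxoethyl}-2-[(6-methyl-2-methylidenehept-5-en-1-yl)oxy]hex-5-enoate
Product: 17 methyl (2S)-2-{2-[2,5-bis(tert-butyldimethylsilyloxy)phenyl]-2-oxoethyl}-2-{[(5E)-7-hydroxy-6-methyl-2-methylidenehept-5-en-1-yl]oxy}hex-5-enoate
Conditions: SeO2 (0.5 equiv), t-BuOOH (3 equiv), salicylic acid (0.1 equiv), CH2Cl2, 0 °C to rt; stop near 70% conversion and recycle 16
Reagents that add atoms: tert-butyl hydroperoxide, CC(C)(C)OO (terminal oxidant; its oxygen is relayed through selenium dioxide, O=[Se]=O)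
Why: SeO2 allylic oxidation (ene reaction then [2,3]-sigmatropic shift) hydroxylates the (E)-methyl group of the only trisubstituted alkene, the 1,1-disubstituted alkene being deactivated by its allylic ether oxygen and the terminal alkene being inert.

Step 8
Reactants: 17 methyl (2S)-2-{2-[2,5-bis(tert-butyldimethylsilyloxy)phenyl]-2-oxoethyl}-2-{[(5E)-7-hydroxy-6-methyl-2-methylidenehept-5-en-1-yl]oxy}hex-5-enoate
Product: 18 methyl (2S)-2-{2-[2,5-bis(tert-butyldimethylsilyloxy)phenyl]-2-oxoethyl}-6-[(3E)-5-hydroxy-4-methylpent-3-en-1-yl]-2,3,4,7-tetrahydrooxepine-2-carboxylate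
Conditions: second-generation Grubbs catalyst RuCl2(=CHPh)(H2IMes)(PCy3) (5 mol%), CH2Cl2 (0.005 M), 40 °C
Reagents that add atoms: none
Why: Ring-closing metathesis of the terminal and 1,1-disubstituted alkenes closes the seven-membered ring with a necessarily cis ring double bond, helped by the quaternary carbon, while the trisubstituted side-chain alkene could only give a cyclobutene or a ten-membered ring and stays out.

Step 9
Reactants: 18 methyl (2S)-2-{2-[2,5-bis(tert-butyldimethylsilyloxy)phenyl]-2-oxoethyl}-6-[(3E)-5-hydroxy-4-methylpent-3-en-1-yl]-2,3,4,7-tetrahydrooxepine-2-carboxylate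
Product: 19 (2S)-2-[2-(2,5-dihydroxyphenyl)-2-oxoethyl]-6-[(3E)-5-hydroxy-4-methylpent-3-en-1-yl]-2,3,4,7-tetrahydrooxepine-2-carboxylic acid
Conditions: LiOH (8 equiv), degassed THF/MeOH/H2O 3:1:1, Ar, 0 °C to rt; then 1 M HCl to pH 3 at 0 °C
Reagents that add atoms: lithium hydroxide, [Li+].[OH-] (its oxygen ends in the carboxyl group)
Why: Hydroxide cleaves both aryl silyl ethers and saponifies the methyl ester in one operation (ester saponification), the phenoxides formed first lowering the acidity of the ketone α-position so that E1cB opening of the β-alkoxy ketone is disfavoured, and the quaternary stereocentre cannot epimerise.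

**Compound list**

1 | but-3-en-1-ylmagnesium bromide (commercial THF solution) | C=CCC[Mg]Br | starting material
2 | dimethyl oxalate | COC(=O)C(=O)OC | starting material
3 | methyl 2-(bromomagnesiooxy)-2-methoxyhex-5-enoate (racemic tetrahedral adduct) | C=CCCC(OC)(O[Mg]Br)C(=O)OC | intermediate (not isolated)
4 | methyl 2-oxohex-5-enoate | C=CCCC(=O)C(=O)OC | intermediate
5 | 1-(2,5-dihydroxyphenyl)ethan-1-one | CC(=O)c1cc(O)ccc1O | starting material
6 | 1-[2,5-bis(tert-butyldimethylsilyloxy)phenyl]ethan-1-one | CC(=O)c1cc(O[Si](C)(C)C(C)(C)C)ccc1O[Si](C)(C)C(C)(C)C | intermediate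
7 | lithium 1-[2,5-bis(tert-butyldimethylsilyloxy)phenyl]ethen-1-olate | [Li]OC(=C)c1cc(O[Si](C)(C)C(C)(C)C)ccc1O[Si](C)(C)C(C)(C)C | intermediate (not isolated)
8 | 3-[2,5-bis(tert-butyldimethylsilyloxy)phenyl]-3-oxopropanoic acid | OC(=O)CC(=O)c1cc(O[Si](C)(C)C(C)(C)C)ccc1O[Si](C)(C)C(C)(C)C | intermediate
9 | (3S)-2-[2,5-bis(tert-butyldimethylsilyloxy)benzoyl]-3-hydroxy-3-(methoxycarbonyl)hept-6-enoic acid (C2 configuration not defined) | C=CCC[C@](C(C(=O)O)C(=O)c1cc(O[Si](C)(C)C(C)(C)C)ccc1O[Si](C)(C)C(C)(C)C)(C(=O)OC)O | intermediate (not isolated)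
10 | methyl (2S)-2-{2-[2,5-bis(tert-butyldimethylsilyloxy)phenyl]-2-oxoethyl}-2-hydroxyhex-5-enoate | C=CCC[C@](CC(=O)c1cc(O[Si](C)(C)C(C)(C)C)ccc1O[Si](C)(C)C(C)(C)C)(C(=O)OC)O | intermediate
11 | 2-methylprop-2-en-1-ol (methallyl alcohol) | CC(=C)CO | starting material
12 | 1-bromo-3-methylbut-2-ene (prenyl bromide) | CC(C)=CCBr | starting material
13 | lithium 2-(lithiomethyl)prop-2-en-1-olate | [Li]CC(=C)CO[Li] | intermediate (not isolated)
14 | 6-methyl-2-methylidenehept-5-en-1-ol | C=C(CO)CCC=C(C)C | intermediate
15 | 6-methyl-2-methylidenehept-5-en-1-yl trifluoromethanesulfonate | C=C(COS(=O)(=O)C(F)(F)F)CCC=C(C)C | intermediate (not isolated)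
16 | methyl (2S)-2-{2-[2,5-bis(tert-butyldimethylsilyloxy)phenyl]-2-oxoethyl}-2-[(6-methyl-2-methylidenehept-5-en-1-yl)oxy]hex-5-enoate | C=CCC[C@](CC(=O)c1cc(O[Si](C)(C)C(C)(C)C)ccc1O[Si](C)(C)C(C)(C)C)(C(=O)OC)OCC(=C)CCC=C(C)C | intermediate
17 | methyl (2S)-2-{2-[2,5-bis(tert-butyldimethylsilyloxy)phenyl]-2-oxoethyl}-2-{[(5E)-7-hydroxy-6-methyl-2-methylidenehept-5-en-1-yl]oxy}hex-5-enoate | C=CCC[C@](CC(=O)c1cc(O[Si](C)(C)C(C)(C)C)ccc1O[Si](C)(C)C(C)(C)C)(C(=O)OC)OCC(=C)CC/C=C(\C)CO | intermediate
18 | methyl (2S)-2-{2-[2,5-bis(tert-butyldimethylsilyloxy)phenyl]-2-oxoethyl}-6-[(3E)-5-hydroxy-4-methylpent-3-en-1-yl]-2,3,4,7-tetrahydrooxepine-2-carboxylate | C/C(=C\CCC1=CCC[C@](CC(=O)c2cc(O[Si](C)(C)C(C)(C)C)ccc2O[Si](C)(C)C(C)(C)C)(C(=O)OC)OC1)CO | intermediate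
19 | (2S)-2-[2-(2,5-dihydroxyphenyl)-2-oxoethyl]-6-[(3E)-5-hydroxy-4-methylpent-3-en-1-yl]-2,3,4,7-tetrahydrooxepine-2-carboxylic acid | C/C(=C\CCC1=CCC[C@](CC(=O)c2cc(O)ccc2O)(C(=O)O)OC1)CO | target

**Step count and risks**

Total step count: 9. Longest linear sequence: 7 steps (steps 2, 3, 4, 6, 7, 8, 9).

The three steps most likely to fail:

Step 4 (the proposed new aldol addition). The risks are self-aldol reaction of the enolisable keto ester 4, simple decarboxylation of 8 back to 6, and insufficient enantioselectivity. The fallback uses known chemistry, sets out from 6 (with 4) and comes back at 10. Ketone 6 is silylated with Me3SiOTf and Et3N (CH2Cl2, 0 °C) to the enol silane 1-[2,5-bis(tert-butyldimethylsilyloxy)phenyl]-1-(trimethylsilyloxy)ethene F1. A Mukaiyama aldol addition of F1 to 4 with the divalent copper bis(oxazoline) complex [Cu((S,S)-t-Bu-box)](OTf)2 (10 mol%, THF, −78 °C), in which 4 chelates copper through both carbonyl groups, gives the silyl ether methyl (2S)-2-{2-[2,5-bis(tert-butyldimethylsilyloxy)phenyl]-2-oxoethyl}-2-(trimethylsilyloxy)hex-5-enoate F2. Treatment with 1 M HCl in THF at 0 °C frees the tertiary alcohol 10. The ligand antipode is chosen by analogy with pyruvate esters; the (R,R) ligand is used if the sense turns out opposite.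

Step 6 (etherification of the hindered tertiary alcohol). The risks are decomposition or cation–olefin cyclisation of triflate 15 before the poorly nucleophilic alcohol reacts. The fallback sets out from 14 (with 10) and comes back at 16. Alcohol 14 is converted with Boc2O and catalytic DMAP into tert-butyl (6-methyl-2-methylidenehept-5-en-1-yl) carbonate F3, and 10 is allylated with F3 and Pd(PPh3)4 (zerovalent palladium, 5 mol%) in THF at 50 °C. This is a neutral Tsuji–Trost allylic etherification; the symmetrical 2-substituted π-allyl unit can give only one regioisomer, and the only base is the tert-butoxide released at palladium. Its own risk is ketone enolisation or retro-aldol cleavage by that tert-butoxide.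

Step 9 (final hydroxide deprotection). The risks are E1cB opening of the β-alkoxy ketone, air oxidation of the hydroquinone under base, and slow hydrolysis of the hindered ester. The fallback sets out from 18 and comes back at 19. The aryl silyl ethers are removed first with Bu4NF buffered with AcOH (THF, 0 °C) to give the diphenol methyl (2S)-2-[2-(2,5-dihydroxyphenyl)-2-oxoethyl]-6-[(3E)-5-hydroxy-4-methylpent-3-en-1-yl]-2,3,4,7-tetrahydrooxepine-2-carboxylate F4. The ester is then cleaved without strong base using Me3SnOH (1,2-dichloroethane, 70 °C), followed by a dilute KHSO4 wash, to give 19.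

**Further compounds**

F1 | step 4 | 1-[2,5-bis(tert-butyldimethylsilyloxy)phenyl]-1-(trimethylsilyloxy)ethene | C=C(O[Si](C)(C)C)c1cc(O[Si](C)(C)C(C)(C)C)ccc1O[Si](C)(C)C(C)(C)C
F2 | step 4 | methyl (2S)-2-{2-[2,5-bis(tert-butyldimethylsilyloxy)phenyl]-2-oxoethyl}-2-(trimethylsilyloxy)hex-5-enoate | C=CCC[C@](CC(=O)c1cc(O[Si](C)(C)C(C)(C)C)ccc1O[Si](C)(C)C(C)(C)C)(C(=O)OC)O[Si](C)(C)C
F3 | step 6 | tert-butyl (6-methyl-2-methylidenehept-5-en-1-yl) carbonate | C=C(COC(=O)OC(C)(C)C)CCC=C(C)C
F4 | step 9 | methyl (2S)-2-[2-(2,5-dihydroxyphenyl)-2-oxoethyl]-6-[(3E)-5-hydroxy-4-methylpent-3-en-1-yl]-2,3,4,7-tetrahydrooxepine-2-carboxylate | C/C(=C\CCC1=CCC[C@](CC(=O)c2cc(O)ccc2O)(C(=O)OC)OC1)CO
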